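The benzoate (C1 carries the ester, C2 and C3 the hydroxyls) is disconnected at C1–C6 by reading the ring as a disguised isomer: C3, C4, C5, C6 and the C3 oxygen form a furan, while C1, C2 and the ester carbon form a β-keto ester. The precursor is therefore tetracosyl 3-(furan-2-yl)-3-oxopropanoate, reached in two routine steps from furan-2-carbonyl chloride, Meldrum's acid and 1-tetracosanol. In one operation, an acid catalyst with a catalytic amount of water opens the furan to a 1,2-diketo aldehyde, the doubly activated C1 methylene condenses with the C6 aldehyde to close the six-membered carbocycle, and enolisation delivers the catechol ester without any redox reagent or protecting group.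

Key step: step 3

Remark: the alkyl group is taken as unbranched tetracosyl (24 carbons); the target has no stereocentre, so no step has to control configuration.

Step 1
Reactants: 1 furan-2-carbonyl chloride; 2 Meldrum's acid (2,2-dimethyl-1,3-dioxane-4,6-dione)
Product: 3 5-[furan-2-yl(hydroxy)methylidene]-2,2-dimethyl-1,3-dioxane-4,6-dione (enol form of furoyl Meldrum's acid)
Conditions: pyridine (2.2 equiv), DMAP (5 mol %), CH2Cl2, 0 °C to rt; cold 1 M HCl wash; crude 3 carried on
Reagents that add atoms: none
Why: Meldrum's acid (pKa about 5) is deprotonated by pyridine and C-acylated by the acid chloride (acylation of an active methylene compound), and the product rests as its hydrogen-bonded enol, which should prevent a second acylation while the furan stays untouched.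

Step 2
Reactants: 3 5-[furan-2-yl(hydroxy)methylidene]-2,2-dimethyl-1,3-dioxane-4,6-dione; 4 1-tetracosanol
Product: 6 tetracosyl 3-(furan-2-yl)-3-oxopropanoate, via furoylketene 5 (not isolated)
Conditions: toluene, 110 °C, N2 (3 in slight excess, 1.1 equiv)
Reagents that add atoms: none
Why: Thermal fragmentation of the acyl Meldrum's acid expels acetone and CO2 to give acylketene 5, which the primary alcohol captures irreversibly to give the β-keto ester (acyl Meldrum's acid alcoholysis); only volatile co-products form, so the waxy alcohol should be consumed completely with near-stoichiometric 3.

Step 3
Reactants: 6 tetracosyl 3-(furan-2-yl)-3-oxopropanoate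
Product: 9 Gentiside K (tetracosyl 2,3-dihydroxybenzoate), via keto aldehyde 7 (not isolated), via cyclohexenedione 8 (not isolated)
Conditions: Sc(OTf)3 (20 mol %), H2O (0.5 equiv), 1,4-dioxane, 100 °C, Ar; then aq. citric acid wash
Reagents that add atoms: none
Why: Proposed new method: the scandium-bound β-keto ester of 6 is a polarised acylfuran whose ring is attacked by water at C6 (after protonation at C5 by the acidic aqua complex, or by conjugate addition), the C3–O–C6 hemiacetal link then opens to keto aldehyde 7 in which the former furan oxygen is the C3 carbonyl, the chelated C1 enol adds to the C6 aldehyde and the same molecule of water is lost again to give 8, and two enolisations (C3=O towards C4, then loss of a C5 proton) aromatise 8 to 9, so that the step is an isomerisation in which no atom of a reagent is retained. The closest known reaction types are the acid-catalysed hydrolytic opening of a furan to a 1,4-dicarbonyl compound followed by intramolecular aldol condensation to an arene (5-(hydroxymethyl)furfural to benzene-1,2,4-triol), the Piancatelli-type attack of water at the 5-position of an acid-activated furan, and the Knoevenagel condensation of β-keto esters, but the combined sequence has not been shown on a 2-furoylacetate. The six-membered carbocycle closes through the new C1–C6 bond by a 6-(enolendo)-exo-trig aldol addition of the C1=C2 enol, a geometrically allowed mode, followed by dehydration. No stereocentre is created. The step needs chemoselectivity for furan hydration over hydrolysis and decarboxylation of the β-keto ester, which the primary alkyl ester and the substoichiometric, continuously regenerated water should secure, and regioselectivity in the ring closure, which is secured because C1 is the only doubly activated carbon and C6 the only aldehyde of 7 and the two are six atoms apart.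

Compound list
1 | furan-2-carbonyl chloride | O=C(Cl)c1ccco1 | starting material
2 | Meldrum's acid (2,2-dimethyl-1,3-dioxane-4,6-dione) | CC1(C)OC(=O)CC(=O)O1 | starting material
3 | 5-[furan-2-yl(hydroxy)methylidene]-2,2-dimethyl-1,3-dioxane-4,6-dione (enol form of furoyl Meldrum's acid) | CC1(C)OC(=O)C(=C(O)c2ccco2)C(=O)O1 | intermediate
4 | 1-tetracosanol | CCCCCCCCCCCCCCCCCCCCCCCCO | starting material
5 | 3-(furan-2-yl)-3-oxoprop-1-en-1-one (furoylketene) | O=C=CC(=O)c1ccco1 | intermediate
6 | tetracosyl 3-(furan-2-yl)-3-oxopropanoate | CCCCCCCCCCCCCCCCCCCCCCCCOC(=O)CC(=O)c1ccco1 | intermediate
7 | tetracosyl 3,4,7-trioxoheptanoate | CCCCCCCCCCCCCCCCCCCCCCCCOC(=O)CC(=O)C(=O)CCC=O | intermediate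
8 | tetracosyl 5,6-dioxocyclohex-1-ene-1-carboxylate | CCCCCCCCCCCCCCCCCCCCCCCCOC(=O)C1=CCCC(=O)C1=O | intermediate
9 | Gentiside K (tetracosyl 2,3-dihydroxybenzoate) | CCCCCCCCCCCCCCCCCCCCCCCCOC(=O)c1cccc(O)c1O | target

Total step count: 3
Longest linear sequence: 3 steps (1 or 2 to 9; 4 enters at step 2)

Steps most likely to fail

1. Step 3 (proposed new method). The acyl-substituted furan may resist hydration at temperatures where other processes take over. These are hydrolysis and decarboxylation of the β-keto ester, re-closure of the opened tricarbonyl to the furan, oligomerisation of the aldehyde, and sequestration of the catalyst by the chelating catechol product. The fallback uses known chemistry and forms the ester bond on a preformed catechol acid. It sets out from 1-tetracosanol 4. Steglich esterification (DCC, DMAP, CH2Cl2/THF) with commercial 2,3-bis(benzyloxy)benzoic acid (O=C(O)c1cccc(OCc2ccccc2)c1OCc1ccccc1) should give tetracosyl 2,3-bis(benzyloxy)benzoate F1. Hydrogenolysis of both benzyl ethers (H2, Pd/C, THF/EtOAc) then comes back to the route at Gentiside K 9; the alkyl ester is inert to these conditions.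

2. Step 2. Capture of the furoylketene by the sparingly soluble long-chain alcohol may be slow, so that ketene dimerisation, or capture by traces of water followed by decarboxylation, competes and unreacted alcohol contaminates the waxy product. The fallback builds the ester bond before the C-acylation and sets out from 4 and 2. Heating the two in toluene at 100 °C should open the dioxanedione by alcoholysis to tetracosyl hydrogen malonate F2. Its magnesium enolate (MgCl2, Et3N, THF/MeCN) is C-acylated by 1 to 2-(furan-2-carbonyl)-3-oxo-3-(tetracosyloxy)propanoic acid F3. F3 loses CO2 on acidic work-up and comes back to the route at 6.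

3. Step 1. O-acylation or incomplete C-acylation by the heteroaroyl chloride, and hydrolytic decomposition of the moisture-sensitive acyl Meldrum's acid during the acidic wash, may erode the material entering step 2. The fallback avoids Meldrum's acid and sets out from 4. DMAP-catalysed transesterification with an excess of commercial ethyl 3-(furan-2-yl)-3-oxopropanoate (CCOC(=O)CC(=O)c1ccco1) in refluxing toluene, with continuous removal of ethanol over 4 Å molecular sieves, should come back to the route at 6, by-passing 3. It is held in reserve because it is an equilibrium that needs an excess of the ethyl ester. No new compound is made (F0).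

Further compounds
F1 | step 3 | tetracosyl 2,3-bis(benzyloxy)benzoate | CCCCCCCCCCCCCCCCCCCCCCCCOC(=O)c1cccc(OCc2ccccc2)c1OCc1ccccc1
F2 | step 2 | tetracosyl hydrogen malonate (3-oxo-3-(tetracosyloxy)propanoic acid) | CCCCCCCCCCCCCCCCCCCCCCCCOC(=O)CC(=O)O
F3 | step 2 | 2-(furan-2-carbonyl)-3-oxo-3-(tetracosyloxy)propanoic acid | CCCCCCCCCCCCCCCCCCCCCCCCOC(=O)C(C(=O)O)C(=O)c1ccco1
F0 | step 1 | none | none
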